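Work in percent of the substrate charged, not in M: a larger charge then shows up as a lost yield.

| flask | substrate | remark | time |
|---|---|---|---|
| red | 0.23 M | run made earlier |  |
| grey | 0.77 M | run made earlier |  |
| ochre | 2.4 M | run made earlier |  |
| zeta | 0.20 M |  | 25 min |
| alpha | 0.40 M |  | 25 min |
| beta | 0.80 M |  | 25 min |
| gamma | 1.5 M |  | 25 min |
| epsilon | 3.0 M |  | 25 min |

| run | time / min | target / % |
|---|---|---|
| red | 1.00 | 0.2 |
| red | 2.50 | 1.0 |
| red | 5.00 | 1.1 |
| red | 12.0 | 6.7 |
| grey | 1.00 | 1.0 |
| grey | 2.50 | 0.7 |
| grey | 5.00 | 0.8 |
| grey | 12.0 | 5.4 |
| ochre | 1.00 | 0.4 |
| ochre | 2.50 | 0.4 |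
| ochre | 5.00 | 0.9 |
| ochre | 12.0 | 3.4 |

(standard deviation of a reading: 0.5 percentage points)

- percentages count the substrate that a species holds: one self-condensation product counts as two
- steps thought possible: 2 substrate -> self-condensation product; substrate <-> intermediate A; intermediate B -> target; intermediate A -> intermediate B
- "hardly changes" means that all values lie within two and a half points (for a concentration: within two and a half percent of the largest)

* [target] at the end for zeta, alpha, beta, gamma, epsilon, in this order
* how that number moves from the first to the last of them (falls, then rises / rises, then falls / hardly changes / falls all the way / rises all the way)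

- Compare two times for the substrate. The route time belongs to substrate going to intermediate A, which is first order as written.
- The condensation time belongs to two substrate meeting, so it shortens as c(substrate) rises.
- Replace the falling c(substrate) curve by its mean. Both times are then constants, and their ratio, a selectivity factor, grows in step with the charge.
- Yield at a fixed time then goes as one over (one plus charge over the equal-time charge).
- The equal-time charge 2.01 M is the charge at which the two times are equal. It is read from the red and ochre yields at 12.0 min, each with a scatter of 0.5 percentage points.
- Test it on the grey run: it gives 5.40 % from the red yield, and the reading is 5.4 %.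
- Carry the equal-time charge from 12.0 min, where the runs stop, to 25 min. This is an assumption.
- Expect epsilon's yield to be 0.441 of zeta's.
- The forecast gives 0.046 M, 0.079 M, 0.125 M, 0.17 M and 0.22 M, and says rises all the way. It lowers its equal-time charge from 2.3 M to 1.1 M, since “dimerisation has about twice the time to act”.
- My reckoning differs. Keep the forecast's zeta value and the carried charge, and epsilon comes to 0.304 M, not 0.22 M.

    2 substrate → self-condensation product (k = 0.00200 M⁻¹ s⁻¹)
    substrate ⇌ intermediate A (K = 17.0, k = 0.00180 s⁻¹)
    intermediate B → target (k = 0.00360 s⁻¹)
    intermediate A → intermediate B (k = 4.70 × 10⁻⁴ s⁻¹)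

- The flasks give 0.0468 M, 0.0833 M, 0.139 M, 0.207 M and 0.299 M, and the row rises all the way. In zeta, the forward making of intermediate A runs 4.5 times ahead of the substrate loss to self-condensation product at 4.97 min and 32 times ahead at 25.0 min, while that product goes from 16.7 % at 12.5 min to 17.8 % at 25.0 min. Epsilon's yield stands at 0.427 of zeta's against the expected 0.441, and gamma's stands at 0.590 against 0.629.

The runs are calculated with constants of no real substance.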